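Carbon numbering used throughout: C1 is the lactone carbonyl, C2–C5 the rest of the ring carbons (C5 bears the ring oxygen), C6–C20 the side chain, C20 the terminal methyl. Compound numbers 1–20 are those of the steps and the compound list.

## Analysis of the target

Target 20 is an unbranched C20 polyketide. C1–C5 and the ring oxygen form a 4-hydroxy-5,6-dihydro-2H-pyran-2-one, the enol form of a 3-oxo-δ-lactone. C5 carries a fifteen-carbon chain (C6–C20) with secondary hydroxyls at C7, C9 and C11 and a nonyl tail (C12–C20). The four stereocentres C5 (R), C7 (R), C9 (S) and C11 (S) are all oxygen-bearing and spaced 1,3: C5/C7 are syn, C7/C9 anti and C9/C11 syn. There is no carbon-branched stereocentre and no ring besides the lactone, so the difficulty is acyclic 1,3-stereocontrol over four carbinols and telling the two chain ends apart. The sensitive part is the β-keto lactone: it is acidic, O5 sits β to the C3 carbonyl (ring-opening elimination under strong base), and the ring-opened β-keto acid decarboxylates. The free 1,3-polyol can also dehydrate, so the lactone is best formed last from a β-keto ester. The plan rests on the anti pair C7/C9 with methylene C8 between them, which is a C2-symmetric unit; each of these centres faces outward a methylene (C6, C10) and then a carbinol that is syn to it (C5, C11). The carbons C6–C10 can therefore come from the C2-symmetric diepoxide 5, joined at both ends to alkynes whose first carbons (C5, C11) become ketones and are reduced under control of the neighbouring hydroxyls.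

## Retrosynthetic reasoning

**Lactone C1–O bond.** The ring of 20 is opened at the ester bond to the tetrahydroxy β-keto ester 19. Only the C5 hydroxyl can return a six-membered ring, so no hydroxyl differentiation is needed for the closure. Compound 19 is masked as the bis-acetonide 18, which hides all four hydroxyls in one protecting pattern until the last step.

**C2–C3 bond.** The β-keto ester 18 is cut between C2 and C3 into aldehyde 16 (C3–C20) and ethyl diazoacetate 17 (C1–C2). This brings the acidic 1,3-dicarbonyl in one neutral, Lewis-acid-catalysed step, late and without a strong base next to the β-oxygen at C5. Aldehyde 16 goes back by oxidation-state and protecting-group changes to alcohol 15 and benzyl ether 14.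

**C5–H and C11–H bonds.** The bis-acetonide 14 comes from tetraol 13, and the two outer carbinols of 13 are traced to the ketones of diketone 12. Both are β to an existing hydroxyl (C7 for C5, C9 for C11), so one chelation-controlled hydride reduction can set both outer centres syn to their inner neighbours. The forward step must bind each hydroxyl to its own carbonyl and deliver hydride from outside the chelate.

**C5=O and C11=O.** Each ketone of 12 is a hydrated alkyne. In diyne diol 9 each alkyne is homopropargylic to a carbinol, so a short O–Si–H tether (compound 10) can deliver silicon, and after oxidation oxygen, to the nearer alkyne carbon only, via the cyclic siloxane 11. This solves the regiochemistry of hydration for both alkynes at once.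

**C5–C6 and C10–C11 bonds.** Diyne diol 9 is cut at the two propargylic bonds into diepoxide 5 (C6–C10), 1-decyne 6 (C11–C20) and benzyl propargyl ether 7 (C3–C5), through the mono-adduct 8. These cuts lie on the unsubstituted epoxide carbons, so bond formation cannot disturb C7 or C9, and the two homotopic ends of 5 remove any question of which end reacts first. The forward reaction has to open each oxirane at CH2 and stop after one opening before the second acetylide is introduced.

**The diepoxide.** Compound 5 is traced to the bis-chlorohydrin 4 and this to diketone 3, in which both centres are set by one catalytic asymmetric hydrogenation. Compound 3 comes from pentane-2,4-dione 1 and chloroacetyl chloride 2 by acyl exchange. A hydrogenation route is preferred to epoxidising a diene and resolving, which would discard most of the material.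

## Alternatives that were turned down

**Alternative 1:** two-directional iodocarbonate closure.
- Disconnection: the C5–O and C11–O bonds are made as the stereo-forming bonds on a C2-symmetric diene.
- Forward key step: the bis(tert-butyl carbonate) A2 of the C4–C12 diene-diol is treated with IBr at low temperature. Each carbonate oxygen closes onto its iodonium-activated terminal alkene to give the bis(iodomethyl) bis(cyclic carbonate) A1, with C5 and C11 set syn through chair-like closures.
- For: the closure is reliably syn-selective, A2 is made without any statistical step (two identical vinyl additions), and the carbinol oxidation level is reached directly. On diastereocontrol at C5 and C11 it is as strong as the chosen reduction, and it avoids the platinum step.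
- Against: A1 ends in two identical CH2I groups (C4 and C12), while the target needs an octyl group on C12 and a C1–C3 acyl unit on C4. The ends must be told apart late, on a valuable intermediate, again statistically. The C4 electrophile also has no reliable direct partner of the acetoacetate type, so further chain-building steps follow.
- Comparison: the chosen plan differentiates the ends in its first C–C bond formation, with cheap alkynes that already carry C3 and the whole C11–C20 tail, and is shorter overall.

**Alternative 2:** oxidative carbonylation of an alkyne to the enol lactone.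
- Disconnection: the C1–C2 bond and the lactone C1–O bond, with C1 coming from CO.
- Forward key step: the C2–C20 homopropargylic alcohol A4 reacts with CO and methanol under Pd(OCOCF3)2/bis(oxazoline) catalysis with p-benzoquinone as oxidant. Methanol adds to C3, CO inserts at C2 and the C5 hydroxyl captures the acyl-palladium to give the 4-methoxy-5,6-dihydropyran-2-one A3.
- For: the heterocycle and C1 are built in one catalytic step, which replaces the debenzylation, oxidation, homologation and lactonisation of the chosen endgame. On step economy at this end it is stronger.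
- Against: A3 is the methyl enol ether, not the free enol. Cleaving this vinylogous carbonate needs hot aqueous acid or hard nucleophiles, which invite ring-opening elimination and dehydration of the polyol. A4 also needs all four stereocentres in place with three different hydroxyl states (free at C5, silyl at C7, ketal at C9/C11), and the free C5 hydroxyl can compete by direct attack on the activated alkyne.
- Comparison: the chosen plan gives the free enol directly at the right oxidation level and uses a single protecting pattern (two acetonides) for all four hydroxyls.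

**Alternative 3:** silyl dithiane linchpin at C9.
- Disconnection: the C9–C10 and C8–C9 bonds, with C9 as an acyl-anion carbon.
- Forward key step: lithiated silyl dithiane A6 (t-BuLi, Et2O) opens epoxide A7 at C10. HMPA and epoxide A8 are then added, a 1,4-Brook shift moves silicon to O11, and the regenerated C9 anion opens A8 at C8 to give A5 (O11 silylated, O7 free). Dithiane removal and a C7-hydroxyl-directed anti reduction would then set C9.
- For: three fragments are joined in one flask in a defined order with no statistical step, and the hydroxyls emerge differentiated. On convergence and coupling selectivity it is stronger.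
- Against: three of the four stereocentres must be supplied separately (A7 by resolution, A8 with two centres in about five steps of its own), C9 still needs dithiane hydrolysis and a reduction, and t-BuLi/HMPA are required. With the same endgame the count is near fifteen steps.
- Comparison: the chosen plan uses the C2 symmetry so that one asymmetric hydrogenation supplies C7 and C9 and the other two centres are relayed from them. The price is a statistical first epoxide opening.

Key step: step 4

Assumption: 20 is drawn as the enol of a 3-oxo-δ-lactone; the route is planned for this tautomeric system, which is expected to rest in the enol form drawn.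

## Route

Step 1
Reactants: 1 pentane-2,4-dione; 2 chloroacetyl chloride
Product: 3 1,5-dichloropentane-2,4-dione
Conditions: AlCl3 (3 equiv), 2 (2.5 equiv), PhNO2, rt → 60 °C; aq. HCl; isolated through the Cu(OAc)2 chelate, released with 10% H2SO4
Reagents that add atoms: none
Why: AlCl3-promoted acyl exchange on a β-diketone: the aluminium chelate of 1 is C-acylated at its central carbon by 2 and the triketone sheds an acetyl group as acetyl chloride, twice over, so that only the central CH2 of 1 is retained between two chloroacetyl units.

Step 2
Reactants: 3 1,5-dichloropentane-2,4-dione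
Product: 4 (2R,4R)-1,5-dichloropentane-2,4-diol
Conditions: RuCl2[(S)-BINAP] (0.2 mol%), H2 (85 bar), MeOH, 75 °C; recrystallisation
Reagents that add atoms: none
Why: Noyori hydrogenation of a β-diketone: the first carbonyl is reduced under ligand control with the second as directing group, and the β-hydroxy ketone is reduced again with the same facial preference to the anti (C2-symmetric) diol; by analogy with 4-chloro-3-oxo esters the (S)-ligand should give the R centres (to be confirmed by the sign of rotation), and crystallisation should remove meso material.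

Step 3
Reactants: 4 (2R,4R)-1,5-dichloropentane-2,4-diol
Product: 5 (2R,4R)-1,2:4,5-diepoxypentane
Conditions: KOH (powdered, 4 equiv), Et2O, rt; distillation
Reagents that add atoms: none
Why: Double intramolecular Williamson (SN2) closure of the bis-chlorohydrin; only the primary C–Cl carbons are attacked, so both carbinol configurations are retained.

Step 4
Reactants: 5 (2R,4R)-1,2:4,5-diepoxypentane; 6 1-decyne; 7 benzyl propargyl ether
Product: 9 (5S,7S)-1-(benzyloxy)octadeca-2,9-diyne-5,7-diol, via epoxy alcohol 8 (not isolated)
Conditions: (a) 6 (1.0 equiv), n-BuLi (1.0 equiv), THF, −78 °C; BF3·OEt2 (1.0 equiv); 5 (1.1 equiv), −78 °C, 1 h; (b) same flask: lithium acetylide of 7 (2.5 equiv, from 7 and n-BuLi, THF, −78 °C), BF3·OEt2 (2.5 equiv), −78 °C, 2 h; aq. NH4Cl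
Reagents that add atoms: none
Why: BF3·OEt2 coordinates the oxirane oxygen and the lithium acetylide attacks the unsubstituted carbon from the back in an SN2 opening, the Yamaguchi alkynylation of terminal epoxides being the closest known reaction type. Stage (a) forms C10–C11 and leaves the alkoxide of 8 as its BF3 adduct; stage (b) forms C5–C6 at the remaining oxirane. No ring is closed and no stereocentre is made: the C–O bonds at C7 and C9 are never broken, so both configurations of 5 pass unchanged into 9. Because the two oxiranes of 5 are homotopic, mono-opening gives a single compound whichever end reacts. The step needs attack at CH2 rather than CH, which the monosubstituted oxirane secures, and mono-addition in stage (a), which is only statistical and is steered by keeping the first acetylide as the limiting partner. The two symmetrical double adducts that accompany 9 differ from it by one benzyloxy group in either direction and should separate on silica. The alkoxide of 8 carries no proton to quench the second acetylide and at −78 °C should not close onto the neighbouring oxirane (4-exo or 5-endo modes).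

Step 5
Reactants: 9 (5S,7S)-1-(benzyloxy)octadeca-2,9-diyne-5,7-diol
Product: 10 (5S,7S)-1-(benzyloxy)-5,7-bis[(dimethylsilyl)oxy]octadeca-2,9-diyne
Conditions: (HMe2Si)2NH (3 equiv), neat, rt → 60 °C; volatiles removed in vacuo
Reagents that add atoms: 1,1,3,3-tetramethyldisilazane, C[SiH](C)N[SiH](C)C
Why: Silazane silylation of both hydroxyls with ammonia as the only by-product; it places one Si–H within reach of the nearer carbon of each alkyne and touches no stereocentre.

Step 6
Reactants: 10 (5S,7S)-1-(benzyloxy)-5,7-bis[(dimethylsilyl)oxy]octadeca-2,9-diyne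
Product: 12 (5R,7R)-1-(benzyloxy)-5,7-dihydroxyoctadecane-3,9-dione, via bis(oxasilolane) 11 (not isolated)
Conditions: H2PtCl6·6H2O (0.5 mol%), THF, rt → 50 °C; then 30% aq. H2O2, KF, KHCO3, THF/MeOH, rt
Reagents that add atoms: hydrogen peroxide, OO
Why: Tamao-type platinum-catalysed intramolecular hydrosilylation: each O–SiMe2–H adds syn across its alkyne in the 5-exo-dig mode, so silicon ends on C5 and C11 only; Tamao–Fleming oxidation then replaces each alkenyl C–Si bond by C–O and the enols tautomerise to the ketones, with C7 and C9 untouched.

Step 7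
Reactants: 12 (5R,7R)-1-(benzyloxy)-5,7-dihydroxyoctadecane-3,9-dione
Product: 13 (3S,5S,7S,9S)-1-(benzyloxy)octadecane-3,5,7,9-tetrol
Conditions: Et2BOMe (2.4 equiv), THF/MeOH (4:1), −78 °C; NaBH4 (2.5 equiv), −78 °C; AcOH; MeOH co-evaporation
Reagents that add atoms: none
Why: Narasaka–Prasad reduction: each hydroxyl is held with its own β-carbonyl in a diethylboron chelate (any hemiketal form reopens on boron binding) and external hydride attacks the half-chair axially, which sets C5 syn to C7 and C11 syn to C9 in one operation.

Step 8
Reactants: 13 (3S,5S,7S,9S)-1-(benzyloxy)octadecane-3,5,7,9-tetrol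
Product: 14 (4S,6S)-4-[2-(benzyloxy)ethyl]-6-{[(4S,6S)-2,2-dimethyl-6-nonyl-1,3-dioxan-4-yl]methyl}-2,2-dimethyl-1,3-dioxane
Conditions: 2,2-dimethoxypropane, PPTS (cat.), CH2Cl2, rt
Reagents that add atoms: 2,2-dimethoxypropane, COC(C)(C)OC
Why: Acid-catalysed transketalisation under thermodynamic control: the syn pairs C5/C7 and C9/C11 give chair dioxanes with both substituents equatorial, whereas the anti pair C7/C9 could only give a twist-boat, so the 5,7:9,11-bis-acetonide should be the sink; the acetonide 13C shifts would also serve as a check of both syn relationships.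

Step 9
Reactants: 14 (4S,6S)-4-[2-(benzyloxy)ethyl]-6-{[(4S,6S)-2,2-dimethyl-6-nonyl-1,3-dioxan-4-yl]methyl}-2,2-dimethyl-1,3-dioxane
Product: 15 2-[(4S,6S)-6-{[(4S,6S)-2,2-dimethyl-6-nonyl-1,3-dioxan-4-yl]methyl}-2,2-dimethyl-1,3-dioxan-4-yl]ethan-1-ol
Conditions: H2 (1 atm), Pd/C (10% palladium on carbon), EtOAc, rt
Reagents that add atoms: none
Why: Hydrogenolysis of the benzyl ether under neutral conditions, which leaves both acetonides and all stereocentres untouched.

Step 10
Reactants: 15 2-[(4S,6S)-6-{[(4S,6S)-2,2-dimethyl-6-nonyl-1,3-dioxan-4-yl]methyl}-2,2-dimethyl-1,3-dioxan-4-yl]ethan-1-ol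
Product: 16 2-[(4R,6R)-6-{[(4S,6S)-2,2-dimethyl-6-nonyl-1,3-dioxan-4-yl]methyl}-2,2-dimethyl-1,3-dioxan-4-yl]acetaldehyde
Conditions: Dess–Martin periodinane (1.3 equiv), NaHCO3, CH2Cl2, 0 °C → rt
Reagents that add atoms: none
Why: Dess–Martin oxidation of the primary alcohol under bicarbonate buffer; the near-neutral, non-basic medium avoids β-elimination of the C5 acetal oxygen and acetonide loss (the R descriptors arise only from the changed substituent priorities).

Step 11
Reactants: 16 2-[(4R,6R)-6-{[(4S,6S)-2,2-dimethyl-6-nonyl-1,3-dioxan-4-yl]methyl}-2,2-dimethyl-1,3-dioxan-4-yl]acetaldehyde; 17 ethyl diazoacetate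
Product: 18 ethyl 4-[(4R,6R)-6-{[(4S,6S)-2,2-dimethyl-6-nonyl-1,3-dioxan-4-yl]methyl}-2,2-dimethyl-1,3-dioxan-4-yl]-3-oxobutanoate
Conditions: SnCl2 (15 mol%), 17 (1.3 equiv), CH2Cl2, rt
Reagents that add atoms: none
Why: Roskamp homologation: SnCl2 activates the aldehyde, the diazo carbon of 17 adds to C3, and a 1,2-hydride shift with loss of N2 gives the β-keto ester, forming the C2–C3 bond without a base that could expel the β-oxygen.

Step 12
Reactants: 18 ethyl 4-[(4R,6R)-6-{[(4S,6S)-2,2-dimethyl-6-nonyl-1,3-dioxan-4-yl]methyl}-2,2-dimethyl-1,3-dioxan-4-yl]-3-oxobutanoate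
Product: 20 (6R)-4-hydroxy-6-[(2R,4S,6S)-2,4,6-trihydroxypentadecyl]-5,6-dihydro-2H-pyran-2-one, via tetrahydroxy keto ester 19 (not isolated)
Conditions: 1 M aq. HCl/THF (1:4), rt; then aq. NaOH to pH 12, 0 °C → rt; then 1 M HCl to pH 2–3, EtOAc extraction
Reagents that add atoms: none
Why: Aqueous acid hydrolyses both isopropylidene ketals to 19; at pH 12 the C5 alkoxide adds to the ester (6-exo-trig lactonisation) with loss of ethoxide and the product is held as its stabilised vinylogous carboxylate until acidification releases enol 20; only the C5 hydroxyl can close a six-membered lactone and no stereocentre is touched.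

## Compound list

1 | pentane-2,4-dione | CC(=O)CC(C)=O | starting material
2 | chloroacetyl chloride | ClCC(Cl)=O | starting material
3 | 1,5-dichloropentane-2,4-dione | ClCC(=O)CC(=O)CCl | intermediate
4 | (2R,4R)-1,5-dichloropentane-2,4-diol | ClC[C@H](O)C[C@@H](O)CCl | intermediate
5 | (2R,4R)-1,2:4,5-diepoxypentane [(2R,2'R)-2,2'-methylenebis(oxirane)] | C1O[C@@H]1C[C@@H]1CO1 | intermediate
6 | 1-decyne | CCCCCCCCC#C | starting material
7 | benzyl propargyl ether [(prop-2-yn-1-yloxy)methyl]benzene | C#CCOCc1ccccc1 | starting material
8 | (2S)-1-[(2R)-oxiran-2-yl]tridec-4-yn-2-ol | CCCCCCCCC#CC[C@H](O)C[C@@H]1CO1 | intermediate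
9 | (5S,7S)-1-(benzyloxy)octadeca-2,9-diyne-5,7-diol | CCCCCCCCC#CC[C@H](O)C[C@@H](O)CC#CCOCc1ccccc1 | intermediate
10 | (5S,7S)-1-(benzyloxy)-5,7-bis[(dimethylsilyl)oxy]octadeca-2,9-diyne | CCCCCCCCC#CC[C@H](O[SiH](C)C)C[C@@H](O[SiH](C)C)CC#CCOCc1ccccc1 | intermediate
11 | (5R)-3-[(E)-2-(benzyloxy)ethylidene]-5-{[(5R)-2,2-dimethyl-3-[(E)-nonylidene]-1,2-oxasilolan-5-yl]methyl}-2,2-dimethyl-1,2-oxasilolane | CCCCCCCC/C=C1\C[C@H](O[Si]1(C)C)C[C@@H](O[Si]2(C)C)C/C2=C\COCc1ccccc1 | intermediate
12 | (5R,7R)-1-(benzyloxy)-5,7-dihydroxyoctadecane-3,9-dione | CCCCCCCCCC(=O)C[C@H](O)C[C@@H](O)CC(=O)CCOCc1ccccc1 | intermediate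
13 | (3S,5S,7S,9S)-1-(benzyloxy)octadecane-3,5,7,9-tetrol | CCCCCCCCC[C@H](O)C[C@H](O)C[C@@H](O)C[C@@H](O)CCOCc1ccccc1 | intermediate
14 | (4S,6S)-4-[2-(benzyloxy)ethyl]-6-{[(4S,6S)-2,2-dimethyl-6-nonyl-1,3-dioxan-4-yl]methyl}-2,2-dimethyl-1,3-dioxane | CCCCCCCCC[C@H]1C[C@H](OC(C)(C)O1)C[C@@H]1C[C@@H](OC(C)(C)O1)CCOCc2ccccc2 | intermediate
15 | 2-[(4S,6S)-6-{[(4S,6S)-2,2-dimethyl-6-nonyl-1,3-dioxan-4-yl]methyl}-2,2-dimethyl-1,3-dioxan-4-yl]ethan-1-ol | CCCCCCCCC[C@H]1C[C@H](OC(C)(C)O1)C[C@@H]1C[C@@H](OC(C)(C)O1)CCO | intermediate
16 | 2-[(4R,6R)-6-{[(4S,6S)-2,2-dimethyl-6-nonyl-1,3-dioxan-4-yl]methyl}-2,2-dimethyl-1,3-dioxan-4-yl]acetaldehyde | CCCCCCCCC[C@H]1C[C@H](OC(C)(C)O1)C[C@@H]1C[C@@H](OC(C)(C)O1)CC=O | intermediate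
17 | ethyl diazoacetate | CCOC(=O)C=[N+]=[N-] | starting material
18 | ethyl 4-[(4R,6R)-6-{[(4S,6S)-2,2-dimethyl-6-nonyl-1,3-dioxan-4-yl]methyl}-2,2-dimethyl-1,3-dioxan-4-yl]-3-oxobutanoate | CCCCCCCCC[C@H]1C[C@H](OC(C)(C)O1)C[C@@H]1C[C@@H](OC(C)(C)O1)CC(=O)CC(=O)OCC | intermediate
19 | ethyl (5R,7R,9S,11S)-5,7,9,11-tetrahydroxy-3-oxoicosanoate | CCCCCCCCC[C@H](O)C[C@H](O)C[C@@H](O)C[C@@H](O)CC(=O)CC(=O)OCC | intermediate
20 | (6R)-4-hydroxy-6-[(2R,4S,6S)-2,4,6-trihydroxypentadecyl]-5,6-dihydro-2H-pyran-2-one | CCCCCCCCC[C@H](O)C[C@H](O)C[C@@H](O)C[C@@H]1CC(O)=CC(=O)O1 | target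

## Step count and least certain steps

Total: 12 steps. Longest linear sequence: 12 steps (1 and 2 to 20); 6, 7 and 17 enter as purchased materials.

**Step 4 (key step).** The first opening is only statistically selective, so over-addition of the decynylide and carry-through of unreacted 5 into stage (b) would lower the material balance. Warming of the acetylide/BF3 mixture would also destroy the nucleophile, and the Lewis acid could induce closure of the epoxy alkoxide. Fallback: the coupling is run stepwise. From 5 (threefold excess, surplus recovered by distillation) and lithium decynylide/BF3·OEt2, the mono-adduct 8 is isolated and silylated (TBSCl, imidazole) to the silyl ether F1. Opening of F1 with the lithium acetylide of 7 and BF3·OEt2 gives the mono-silylated diyne F2, and Bu4NF returns the route to 9.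

**Step 6.** Hydrosilylation may stop short or lose regiocontrol at the ether-bearing alkyne. During the basic peroxide oxidation the β-benzyloxy ketone may lose benzyl alcohol by E1cB elimination, or the β-hydroxy ketones may undergo retro-aldol cleavage or dehydration. Fallback: the ketones are brought in as dithianes and the alkynes are avoided. From 5, lithiated 2-nonyl-1,3-dithiane F3 (from decanal and propane-1,3-dithiol; n-BuLi, THF) opens one oxirane to the epoxy alcohol F5. Lithiated 2-[2-(benzyloxy)ethyl]-1,3-dithiane F4 (from 3-(benzyloxy)propanal) opens the other to the bis-dithiane diol F6. Hydrolysis of both dithianes (MeI, CaCO3, aq. MeCN) rejoins the route at 12.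

**Step 11.** The Lewis acid may trigger migration or opening of the neighbouring acetonide, β-elimination at C4/C5, or epoxide formation in place of the hydride shift. Fallback: from 16, addition of the lithium enolate of ethyl acetate (LiN(i-Pr)2, EtOAc, THF, −78 °C) gives the β-hydroxy ester F7 as a mixture of C3 epimers, and Dess–Martin oxidation rejoins the route at 18.

**Step 12.** Saponification of the ethyl ester may outrun lactonisation and be followed by decarboxylation, the dihydropyranone may open by elimination at high pH, and the acid stage may dehydrate the polyol. Fallback: an acid-only endgame. From 16, Roskamp homologation with tert-butyl diazoacetate (SnCl2, CH2Cl2) gives the tert-butyl β-keto ester F8. CF3CO2H in wet CH2Cl2 then removes both acetonides and the tert-butyl group and lactonises in the same medium, arriving at 20.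

## Further compounds

F1 | step 4 | tert-butyldimethyl({(2S)-1-[(2R)-oxiran-2-yl]tridec-4-yn-2-yl}oxy)silane | CCCCCCCCC#CC[C@H](O[Si](C)(C)C(C)(C)C)C[C@@H]1CO1
F2 | step 4 | (5S,7S)-1-(benzyloxy)-7-[(tert-butyldimethylsilyl)oxy]octadeca-2,9-diyn-5-ol | CCCCCCCCC#CC[C@H](O[Si](C)(C)C(C)(C)C)C[C@@H](O)CC#CCOCc1ccccc1
F3 | step 6 | 2-nonyl-1,3-dithiane | CCCCCCCCCC1SCCCS1
F4 | step 6 | 2-[2-(benzyloxy)ethyl]-1,3-dithiane | C1CSC(CCOCc2ccccc2)SC1
F5 | step 6 | (2R)-1-(2-nonyl-1,3-dithian-2-yl)-3-[(2R)-oxiran-2-yl]propan-2-ol | CCCCCCCCCC1(SCCCS1)C[C@H](O)C[C@@H]1CO1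
F6 | step 6 | (2R,4R)-1-{2-[2-(benzyloxy)ethyl]-1,3-dithian-2-yl}-5-(2-nonyl-1,3-dithian-2-yl)pentane-2,4-diol | CCCCCCCCCC1(SCCCS1)C[C@H](O)C[C@@H](O)CC1(SCCCS1)CCOCc1ccccc1
F7 | step 11 | ethyl 3-hydroxy-4-[bis-acetonide dioxanyl unit of 16]butanoate, the 3-hydroxy analogue of 18 (both C3 epimers) | CCCCCCCCC[C@H]1C[C@H](OC(C)(C)O1)C[C@@H]1C[C@@H](OC(C)(C)O1)CC(O)CC(=O)OCC
F8 | step 12 | tert-butyl 4-[(4R,6R)-6-{[(4S,6S)-2,2-dimethyl-6-nonyl-1,3-dioxan-4-yl]methyl}-2,2-dimethyl-1,3-dioxan-4-yl]-3-oxobutanoate | CCCCCCCCC[C@H]1C[C@H](OC(C)(C)O1)C[C@@H]1C[C@@H](OC(C)(C)O1)CC(=O)CC(=O)OC(C)(C)C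
A1 | alternative 1 | C4–C12 bis(iodomethyl) bis(cyclic carbonate), 4-(iodomethyl)-6-{[6-(iodomethyl)-2-oxo-1,3-dioxan-4-yl]methyl}-1,3-dioxan-2-one configured at C5, C7, C9 and C11 as in 20 | IC[C@H]1C[C@H](OC(=O)O1)C[C@@H]2C[C@H](CI)OC(=O)O2
A2 | alternative 1 | di-tert-butyl (4S,6S)-nona-1,8-diene-4,6-diyl dicarbonate | C=CC[C@H](OC(=O)OC(C)(C)C)C[C@@H](OC(=O)OC(C)(C)C)CC=C
A3 | alternative 2 | (6R)-6-{(2R)-2-[(tert-butyldimethylsilyl)oxy]-3-[(4S,6S)-2,2-dimethyl-6-nonyl-1,3-dioxan-4-yl]propyl}-4-methoxy-5,6-dihydro-2H-pyran-2-one | CCCCCCCCC[C@H]1C[C@H](OC(C)(C)O1)C[C@@H](O[Si](C)(C)C(C)(C)C)C[C@@H]2CC(OC)=CC(=O)O2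
A4 | alternative 2 | C2–C20 homopropargylic alcohol with free C5 hydroxyl, C7 tert-butyldimethylsilyl ether and C9/C11 acetonide, configured as in 20 | CCCCCCCCC[C@H]1C[C@H](OC(C)(C)O1)C[C@@H](O[Si](C)(C)C(C)(C)C)C[C@@H](O)CC#C
A5 | alternative 3 | C3–C20 dithiane with O11 silylated and O7 free, configured at C5, C7 and C11 as in 20 | CCCCCCCCC[C@H](O[Si](C)(C)C(C)(C)C)CC1(SCCCS1)C[C@@H](O)C[C@@H](O[Si](C)(C)C(C)(C)C)CCOCc1ccccc1
A6 | alternative 3 | 2-(tert-butyldimethylsilyl)-1,3-dithiane | CC(C)(C)[Si](C)(C)C1SCCCS1
A7 | alternative 3 | (S)-2-nonyloxirane | CCCCCCCCC[C@H]1CO1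
A8 | alternative 3 | tert-butyl({(2S)-4-(benzyloxy)-1-[(2S)-oxiran-2-yl]butan-2-yl}oxy)dimethylsilane | C1O[C@H]1C[C@@H](O[Si](C)(C)C(C)(C)C)CCOCc1ccccc1
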